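The runs were computed with made-up constants; the scatter is artificial.

The constants of the three proposed steps are hidden, so I read time scales from the runs, in which, by the proposed steps, catalyst turns substrate and dissolved gas into product while added ligand ties catalyst up as idle complex.

| flask | substrate | gas phase | catalyst | added ligand | remark | time |
|---|---|---|---|---|---|---|
| Friday's | 0.010 M | 1.3 mM (held) | 5 mol% | 3.2 mM | run made earlier |  |
| Thursday's | 0.010 M | 1.3 mM (held) | 20 mol% | 3.2 mM | run made earlier |  |
| Tuesday's | 0.020 M | 1.3 mM (held) | 10 mol% | 3.2 mM | run made earlier |  |
| flask | 0.010 M | 1.3 mM (held) | 10 mol% | 3.2 mM |  | 10 min |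

| run | time / min | product / % | substrate / % |
|---|---|---|---|
| Friday's | 0.667 | 7 | 94 |
| Friday's | 1.33 | 12 | 87 |
| Friday's | 3.00 | 14 | 83 |
| Friday's | 8.00 | 19 | 82 |
| Thursday's | 2.00 | 48 | 53 |
| Thursday's | 4.00 | 60 | 42 |
| Thursday's | 6.00 | 65 | 37 |
| Thursday's | 8.00 | 72 | 28 |
| Tuesday's | 1.00 | 30 | 69 |
| Tuesday's | 3.00 | 49 | 52 |
| Tuesday's | 5.00 | 60 | 39 |
| Tuesday's | 8.00 | 70 | 31 |

(scatter of a reading: 2 percentage points)

- at the start none of the gas is dissolved
- what was read earlier has a scatter of 2 percentage points, one standard deviation
- steps that have been proposed: catalyst + added ligand <-> idle complex; substrate + dissolved gas + catalyst -> catalyst + product; gas phase <-> dissolved gas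

* product at 10 min, in percent of the substrate charged
* the change that raises the amount of product at 10 min, in percent of the substrate charged most ("none" if none brings more than 2 percentage points) (amber / violet / red / none)
* amount of product at 10 min, in percent of the substrate charged, after amber

- amber: doubling the amount of catalyst, all else as stated
- violet: doubling the transfer coefficient of the gas phase, all else as stated
- red: doubling the saturation concentration of gas phase, all else as stated

The first rung is the gas: Friday's run already shows 7 % product at 0.667 min, with no lag to read, so I take the dissolved gas as full from the first reading on. The next rung is a burst: Friday's product reaches 12 % by 1.33 min, then gains 5 percentage points between 3.00 min and 8.00 min. Thursday's and Tuesday's runs both hold 2.00 mM of catalyst, and at 8.00 min they stand at 72 % and 70 % although Tuesday's substrate is twice Thursday's. So at an equal catalyst charge these two runs read like a pseudo-first-order fall of the fraction of substrate, and I count the catalyst by its charge, not its mol%. I call minus the logarithm of the fraction left the exposure.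

The last rung is the tail. Catalyst is the smaller charge of the binding, with 1.00 mM in the flask against 3.2 mM of ligand. If it ends up bound, free catalyst follows the ligand ratio, catalyst charged over ligand left after binding it: 0.455 in the flask and 1.67 on Thursday. Thursday's substrate, from 42 % to 28 % between 4.00 min and 8.00 min, gives a tail constant of 0.101 min⁻¹, so the flask gets 0.0276 min⁻¹. Its tail time of 36.2 min is longer than the 10 min asked. Thursday's burst exposure, what remains at 8.00 min after the tail, is 0.462. With the ligand charge equal, I scale it by catalyst charge to 0.231. The flask's exposure of 0.507 then gives 39.8 % product. Amber is Thursday's recipe, giving 77.1 %. Red, which I take as doubling both terms, gives 63.8 %, less than amber, and violet speeds a rung I take as over by the first reading.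

The forecast says 44 %, amber and 76 %, reading the runs as “free catalyst being gradually tied up by added ligand”; my product for the flask is lower than its figure, and my choice is the same. The flask gives 42.8 %; amber adds 33 points, red 25 points and violet 0.86 points, and amber reaches 75.8 %.

    catalyst + added ligand ⇌ idle complex (K = 4900 M⁻¹, k = 5.90 M⁻¹ s⁻¹)
    substrate + dissolved gas + catalyst → catalyst + product (k = 4500 M⁻² s⁻¹)
    gas phase ⇌ dissolved gas, rate k3*(csat - [dissolved gas]) (kL = 0.390 s⁻¹)

At 10.0 min the flask's idle complex over ligand left stands at 0.402, against the ligand ratio of 0.455, and 8.22 % of its catalyst charge is free. The neighbouring flask holds 0.0060 M of substrate at the same mol%, so its ligand ratio is 0.231. That makes its tail constant 0.0140 min⁻¹ and its burst exposure 0.139, and the same reckoning gives 24.3 % product. That neighbouring flask gives 26.9 % at 10.0 min, with 73.1 % of its substrate left.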